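I started with an easy division, 53.0 % for Friday's: the nucleophile charge over two electrophile charges. I called this the ceiling, the share of the electrophile that the nucleophile charge pays for at two nucleophiles each.

| flask | electrophile | nucleophile | solid base | remark | time |
|---|---|---|---|---|---|
| autumn | 0.50 M | 0.75 M | 0.75 M | run made earlier |  |
| spring | 0.50 M | 1.3 M | 0.75 M | run made earlier |  |
| Friday's | 0.50 M | 0.530 M | 0.750 M |  | 80 min |
| Tuesday's | 0.50 M | 1.10 M | 0.750 M |  | 80 min |

- autumn (time / min: electrophile / %, target / %): 6.00: 63.0, 35.4; 12.0: 48.1, 52.2; 15.0: 41.9, 56.3; 25.0: 31.1, 65.6; 30.0: 30.8, 69.4; 40.0: 26.3, 73.7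
- spring (time / min: electrophile / %, target / %): 3.00: 62.0, 36.2; 5.00: 48.4, 48.2; 8.00: 36.5, 64.1; 12.0: 25.1, 74.9; 15.0: 19.9, 80.4; 25.0: 9.4, 90.7; 40.0: 4.0, 96.3

(standard deviation of a reading: 1 percentage point)

- part of the electrophile that has reacted at the end, Friday's
- part of the electrophile that has reacted at the end, Tuesday's
- what raising the concentration of nucleophile from its lowest to its highest value here does to the part of the electrophile that has reacted (changes below 5 percentage points count as none) (it falls / no change / it rises)

- given per volume of solution although it is solid: solid base
- at the start none of the solid base is in solution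

I held the ceiling against the tables. Autumn's ceiling was 75.0 %, and its target reached 73.7 % at 40.0 min. Its electrophile column slowed, going from 31.1 % at 25.0 min to 26.3 %. Spring's ceiling was 130 %, above the whole charge, and its electrophile column fell to 4.0 % at 40.0 min.

So I read two phases: a fast climb to the ceiling, then a creep. I took the creep from autumn's last readings, with their scatter. I gave Friday's autumn's 40.0 min to reach its ceiling, which left 40.0 min of creep, worth 13 percentage points. My figure for Friday's was 65.8 %.

Tuesday's ceiling was 110 %, so there the electrophile is the limiting reagent. With 80 min allowed, I committed to about spring's 96.3 % or a little more. The part reacted therefore rises, by about 30 points on my figures, against the 5 points that counts as a change.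

The forecast gave 65 % for Friday's and 98 % for Tuesday's, and said it rises, with “the limit is 53%, plus regeneration over 80 min, giving about 65%”.

The flasks gave 67.4 % for Friday's and 98.2 % for Tuesday's, and it rises by 31 points.

    electrophile + nucleophile → acid set free + target (k = 0.141 M⁻¹ min⁻¹)
    nucleophile + acid set free ⇌ protonated nucleophile, settled at all times (K = 200 M⁻¹)
    acid set free + free base ⇌ salt of the base, settled at all times (K = 5700 M⁻¹)
    nucleophile + acid set free ⇌ idle adduct, settled at all times (K = 170 M⁻¹)
    solid base ⇌ free base, rate k5*(cs5 - [free base]) while solid is left; crystals form when [free base] > cs5 (solubility = 0.410 M, k = 0.00556 min⁻¹)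
    acid set free → by-product carried off (k = 0.00562 min⁻¹)

The main reason Tuesday's stood above Friday's was its larger nucleophile charge: with Friday's charge, Tuesday's flask gave 67.4 % instead of 98.2 %. Friday's ended 14 points above its ceiling. Friday's kept 75.8 % of its solid base, and the dissolved part lifts the ceiling by 18 points. A flask like Friday's with 0.21 M of nucleophile has a ceiling of 21.0 %, or 39.0 % with its own lift. That flask gave 36.0 %.

Readings and results are calculated on assumed constants, noise included.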